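**Retrosynthetic overview**

1. Numbering follows benzofuran (O1, C2, C3, C3a, C4–C7, C7a); ring A is the guaiacyl ring on C2, ring B the benzo ring. Endgame: sulfation of the only free hydroxyl and global desilylation; the C5 chain comes from a sterically directed C–H borylation and an acrylate conjugate addition.
2. Key disconnection: the O1–C7a bond is cut together with the C7–OMe bond, so ring B of the precursor is a bare 2-iodophenyl group. A palladium/norbornene relay puts the methoxy group on C7 and closes the dihydrofuran ring at C7a in one operation.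
3. Enabling feature: C7a of ring B carries iodine and has exactly one free ortho C–H (C7), while the other ortho carbon (C3a) carries the chain C3–C2–OH, whose oxygen reaches C7a in a five-membered ring. O1/C7a and OMe/C7 are neighbours, as an ipso/ortho relay requires.
4. The precursor comes from an Evans syn aldol reaction of the N-(2-iodophenylacetyl)oxazolidinone with silyl-protected vanillin (sets C2 and C3) and reductive removal of the auxiliary. Aryl C–O bond formation touches neither centre, so the syn diol gives the 2,3-trans ring.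
5. Ring order: rings A and B are bought as benzene rings; the dihydrofuran ring is the only ring formed (step 6).

Key step: step 6

Remark: the target is drawn as the free alkyl hydrogen sulfate, so the final pyridinium sulfate is taken through cation exchange to the acid form.

**Route**

Step 1
Reactants: 1 2-(2-iodophenyl)acetic acid; 2 (S)-4-benzyloxazolidin-2-one
Product: 4 (S)-4-benzyl-3-[2-(2-iodophenyl)acetyl]oxazolidin-2-one, via mixed pivalic anhydride 3 (not isolated)
Conditions: PivCl, Et3N, THF, −20 °C; then 2, LiCl, −20 °C to rt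
Reagents that add atoms: none
Why: Mixed-anhydride N-acylation of an oxazolidinone is standard for arylacetic acids; the less hindered arylacetyl carbonyl of 3 is attacked and no stereocentre is involved.

Step 2
Reactants: 5 vanillin (4-hydroxy-3-methoxybenzaldehyde)
Product: 6 3-methoxy-4-(triisopropylsilyloxy)benzaldehyde
Conditions: TIPSCl, imidazole, DMF, rt
Reagents that add atoms: triisopropylsilyl chloride CC(C)[Si](Cl)(C(C)C)C(C)C
Why: Phenol silylation; the bulky silyl ether is chosen because it has no unhindered aryl C–H for step 7, should resist the carbonate base of step 6, and leaves with fluoride at the end.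

Step 3
Reactants: 4 (S)-4-benzyl-3-[2-(2-iodophenyl)acetyl]oxazolidin-2-one; 6 3-methoxy-4-(triisopropylsilyloxy)benzaldehyde
Product: 9 (S)-4-benzyl-3-[(2S,3S)-3-hydroxy-2-(2-iodophenyl)-3-[3-methoxy-4-(triisopropylsilyloxy)phenyl]propanoyl]oxazolidin-2-one, via Z-dibutylboron enolate 7 (not isolated), via dibutylboron aldolate 8 (not isolated)
Conditions: Bu2BOTf, i-Pr2NEt, CH2Cl2, −78 to 0 °C; then 6, −78 to 0 °C; then pH 7 buffer, MeOH, H2O2, 0 °C
Reagents that add atoms: none
Why: Evans syn aldol reaction: the Z-boron enolate 7 adds to 6 through a chair Zimmerman–Traxler transition state on the enolate face away from the auxiliary benzyl group, so the (S)-auxiliary should set both stereocentres (the future C3 and C2) as the (2S,3S) syn adduct.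

Step 4
Reactants: 9 the syn aldol adduct
Product: 10 (1S,2R)-2-(2-iodophenyl)-1-[3-methoxy-4-(triisopropylsilyloxy)phenyl]propane-1,3-diol
Conditions: LiBH4, MeOH (1 equiv), THF, 0 °C
Reagents that add atoms: none
Why: Reductive cleavage of the N-acyl oxazolidinone (hydride attack at the exocyclic carbonyl) should give the primary alcohol without touching either stereocentre; the change of descriptors from (2S,3S) to (1S,2R) is only a change of CIP priorities.

Step 5
Reactants: 10 the syn 1,3-diol
Product: 11 (1S,2R)-2-(2-iodophenyl)-1-[3-methoxy-4-(triisopropylsilyloxy)phenyl]-3-(triisopropylsilyloxy)propan-1-ol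
Conditions: TIPSCl (1.05 equiv), imidazole, CH2Cl2, 0 °C
Reagents that add atoms: triisopropylsilyl chloride CC(C)[Si](Cl)(C(C)C)C(C)C
Why: Selective silylation of the primary over the hindered secondary benzylic hydroxyl with a bulky silyl chloride leaves exactly one free hydroxyl, the one that becomes O1.

Step 6
Reactants: 11 the iodo alcohol
Product: 12 (2S,3R)-7-methoxy-2-[3-methoxy-4-(triisopropylsilyloxy)phenyl]-3-[(triisopropylsilyloxy)methyl]-2,3-dihydro-1-benzofuran
Conditions: Pd(OAc)2 (10 mol%), RuPhos (20 mol%), 7-bromonorbornene (1 equiv), MeON(SO2Ph)2 (2 equiv), Cs2CO3 (3 equiv), 1,4-dioxane, 100 °C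
Reagents that add atoms: N-methoxy-N-(phenylsulfonyl)benzenesulfonamide CON(S(=O)(=O)c1ccccc1)S(=O)(=O)c1ccccc1
Why: Proposed new method: oxidative addition of the C7a–I bond to zerovalent palladium, exo insertion of the norbornene and palladation of the only free ortho C–H (C7) give an aryl–norbornyl palladacycle, whose electron-rich divalent palladium attacks the oxygen of the N-methoxy sulfonimide (SN2 at oxygen, sulfonimide anion as leaving group) and reductively eliminates the C7–OMe bond; with both ortho positions now filled, β-carbon elimination expels the norbornene, and the C2 alkoxide held on the aryl palladium in a six-membered oxapalladacycle (Pd, C7a, C3a, C3, C2, O1) closes the O1–C7a bond by C(sp2)–O reductive elimination, returning zerovalent palladium. The closest known reactions are the palladium/norbornene (Catellani-type) ortho-C–H methoxylation of aryl iodides with N,N-bis(sulfonyl)methoxyamines, run with an olefin or hydride at the ipso carbon, and the palladium/norbornene annulation of aryl iodides with epoxides, which ends in the same alkoxide C–O reductive elimination to a 2,3-dihydrobenzofuran; using a tethered alcohol as the ipso terminator of the methoxylation is the new element. The single ring closed is the dihydrofuran ring, a five-membered closure at the ipso carbon through the six-membered oxapalladacycle. No stereocentre is made: C2 and C3 come from step 3 and neither is a reacting centre (O1 stays on C2, the new bond is to an sp2 carbon), so the syn 1,3-diol geometry of 11 becomes the 2,3-trans ring of 12 with retention at both. The step needs the norbornene relay to run before ipso closure and needs only the secondary hydroxyl to close; the first should hold because norbornene insertion is far faster than C–O reductive elimination from a mono-ortho-substituted aryl palladium alkoxide (the order seen when olefins tethered to the aryl iodide wait for ortho alkylation before the Heck closure) while the bulky RuPhos speeds the final elimination from the di-ortho-substituted aryl, and the second because the primary hydroxyl is silylated and C7 is the only ortho C–H next to iodine.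

Step 7
Reactants: 12 the 7-methoxy dihydrobenzofuran
Product: 13 (2S,3R)-7-methoxy-2-[3-methoxy-4-(triisopropylsilyloxy)phenyl]-5-(4,4,5,5-tetramethyl-1,3,2-dioxaborolan-2-yl)-3-[(triisopropylsilyloxy)methyl]-2,3-dihydro-1-benzofuran
Conditions: [Ir(cod)OMe]2 (1.5 mol%), 4,4′-di-tert-butyl-2,2′-bipyridine (3 mol%), B2pin2 (1 equiv), THF, 80 °C
Reagents that add atoms: bis(pinacolato)diboron CC1(C)OB(OC1(C)C)B1OC(C)(C)C(C)(C)O1
Why: Iridium-catalysed aromatic C–H borylation is sterically controlled, and C5 of ring B is the only aryl C–H in 12 without an ortho substituent (C4 is next to C3a, C6 next to OMe, every C–H of ring A is next to a substituent), so the 1,2,3-pattern made in step 6 should direct boron to C5.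

Step 8
Reactants: 13 the C5 pinacol boronate
Product: 14 ethyl 3-[(2S,3R)-7-methoxy-2-[3-methoxy-4-(triisopropylsilyloxy)phenyl]-3-[(triisopropylsilyloxy)methyl]-2,3-dihydro-1-benzofuran-5-yl]propanoate
Conditions: [Rh(cod)OH]2 (3 mol%), ethyl acrylate (3 equiv), 1,4-dioxane/H2O (10:1), 60 °C
Reagents that add atoms: ethyl acrylate C=CC(=O)OCC
Why: Rhodium-catalysed conjugate addition of an arylboron reagent to an acrylate (Hayashi–Miyaura reaction): aryl transfer from boron to the rhodium hydroxide, acrylate insertion and protonolysis of the rhodium enolate by water should give the saturated three-carbon ester under base-free conditions that spare both silyl ethers.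

Step 9
Reactants: 14 the ethyl propanoate
Product: 15 3-[(2S,3R)-7-methoxy-2-[3-methoxy-4-(triisopropylsilyloxy)phenyl]-3-[(triisopropylsilyloxy)methyl]-2,3-dihydro-1-benzofuran-5-yl]propan-1-ol
Conditions: i-Bu2AlH (2.5 equiv), CH2Cl2, −78 to 0 °C; Rochelle salt work-up
Reagents that add atoms: none
Why: Hydride reduction of the ester to the primary alcohol leaves silyl ethers, aryl ethers and both stereocentres untouched, and this alcohol is now the only free hydroxyl.

Step 10
Reactants: 15 the propanol
Product: 16 pyridinium 3-[(2S,3R)-7-methoxy-2-[3-methoxy-4-(triisopropylsilyloxy)phenyl]-3-[(triisopropylsilyloxy)methyl]-2,3-dihydro-1-benzofuran-5-yl]propyl sulfate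
Conditions: SO3·pyridine (3 equiv), pyridine, 0 °C to rt
Reagents that add atoms: sulfur trioxide–pyridine complex O=S(=O)=O.c1ccncc1
Why: O-Sulfation of a primary alcohol with the SO3·pyridine complex; only the chain hydroxyl is free, so the sulfate should go on at that position alone and be isolated as its pyridinium salt.

Step 11
Reactants: 16 the bis-silylated pyridinium sulfate
Product: 18 3-[(2S,3R)-2-(4-hydroxy-3-methoxyphenyl)-3-(hydroxymethyl)-7-methoxy-2,3-dihydro-1-benzofuran-5-yl]propyl hydrogen sulfate, via desilylated pyridinium salt 17 (not isolated)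
Conditions: HF·pyridine, pyridine, THF, 0 °C to rt; then Dowex 50W (H+ form), MeOH/H2O, 0 °C
Reagents that add atoms: none
Why: Fluoride cleavage of both Si–O bonds (aryl and primary alkyl silyl ethers) under pyridine-buffered conditions that a sulfate monoester anion should tolerate, followed by cold cation exchange to the free hydrogen sulfate; no stereocentre is involved.

**Compound list**

1 | 2-(2-iodophenyl)acetic acid | OC(=O)Cc1ccccc1I | starting material
2 | (S)-4-benzyloxazolidin-2-one | O=C1N[C@@H](Cc2ccccc2)CO1 | starting material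
3 | 2-(2-iodophenyl)acetic pivalic anhydride | CC(C)(C)C(=O)OC(=O)Cc1ccccc1I | intermediate
4 | (S)-4-benzyl-3-[2-(2-iodophenyl)acetyl]oxazolidin-2-one | O=C(Cc1ccccc1I)N1[C@@H](Cc2ccccc2)COC1=O | intermediate
5 | vanillin (4-hydroxy-3-methoxybenzaldehyde) | COc1cc(C=O)ccc1O | starting material
6 | 3-methoxy-4-(triisopropylsilyloxy)benzaldehyde | COc1cc(C=O)ccc1O[Si](C(C)C)(C(C)C)C(C)C | intermediate
7 | Z-dibutylboron enolate of 4 | CCCCB(CCCC)O/C(=C\c1ccccc1I)N1[C@@H](Cc2ccccc2)COC1=O | intermediate
8 | dibutylboron aldolate of 9 | COc1cc([C@@H](OB(CCCC)CCCC)[C@H](c2ccccc2I)C(=O)N2[C@@H](Cc3ccccc3)COC2=O)ccc1O[Si](C(C)C)(C(C)C)C(C)C | intermediate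
9 | (S)-4-benzyl-3-[(2S,3S)-3-hydroxy-2-(2-iodophenyl)-3-[3-methoxy-4-(triisopropylsilyloxy)phenyl]propanoyl]oxazolidin-2-one | COc1cc([C@@H](O)[C@H](c2ccccc2I)C(=O)N2[C@@H](Cc3ccccc3)COC2=O)ccc1O[Si](C(C)C)(C(C)C)C(C)C | intermediate
10 | (1S,2R)-2-(2-iodophenyl)-1-[3-methoxy-4-(triisopropylsilyloxy)phenyl]propane-1,3-diol | COc1cc([C@@H](O)[C@H](c2ccccc2I)CO)ccc1O[Si](C(C)C)(C(C)C)C(C)C | intermediate
11 | (1S,2R)-2-(2-iodophenyl)-1-[3-methoxy-4-(triisopropylsilyloxy)phenyl]-3-(triisopropylsilyloxy)propan-1-ol | COc1cc([C@@H](O)[C@H](c2ccccc2I)CO[Si](C(C)C)(C(C)C)C(C)C)ccc1O[Si](C(C)C)(C(C)C)C(C)C | intermediate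
12 | (2S,3R)-7-methoxy-2-[3-methoxy-4-(triisopropylsilyloxy)phenyl]-3-[(triisopropylsilyloxy)methyl]-2,3-dihydro-1-benzofuran | COc1cc([C@H]2Oc3c(OC)cccc3[C@@H]2CO[Si](C(C)C)(C(C)C)C(C)C)ccc1O[Si](C(C)C)(C(C)C)C(C)C | intermediate
13 | (2S,3R)-7-methoxy-2-[3-methoxy-4-(triisopropylsilyloxy)phenyl]-5-(4,4,5,5-tetramethyl-1,3,2-dioxaborolan-2-yl)-3-[(triisopropylsilyloxy)methyl]-2,3-dihydro-1-benzofuran | COc1cc([C@H]2Oc3c(OC)cc(B4OC(C)(C)C(C)(C)O4)cc3[C@@H]2CO[Si](C(C)C)(C(C)C)C(C)C)ccc1O[Si](C(C)C)(C(C)C)C(C)C | intermediate
14 | ethyl 3-[(2S,3R)-7-methoxy-2-[3-methoxy-4-(triisopropylsilyloxy)phenyl]-3-[(triisopropylsilyloxy)methyl]-2,3-dihydro-1-benzofuran-5-yl]propanoate | COc1cc([C@H]2Oc3c(OC)cc(CCC(=O)OCC)cc3[C@@H]2CO[Si](C(C)C)(C(C)C)C(C)C)ccc1O[Si](C(C)C)(C(C)C)C(C)C | intermediate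
15 | 3-[(2S,3R)-7-methoxy-2-[3-methoxy-4-(triisopropylsilyloxy)phenyl]-3-[(triisopropylsilyloxy)methyl]-2,3-dihydro-1-benzofuran-5-yl]propan-1-ol | COc1cc([C@H]2Oc3c(OC)cc(CCCO)cc3[C@@H]2CO[Si](C(C)C)(C(C)C)C(C)C)ccc1O[Si](C(C)C)(C(C)C)C(C)C | intermediate
16 | pyridinium 3-[(2S,3R)-7-methoxy-2-[3-methoxy-4-(triisopropylsilyloxy)phenyl]-3-[(triisopropylsilyloxy)methyl]-2,3-dihydro-1-benzofuran-5-yl]propyl sulfate | COc1cc([C@H]2Oc3c(OC)cc(CCCOS(=O)(=O)[O-])cc3[C@@H]2CO[Si](C(C)C)(C(C)C)C(C)C)ccc1O[Si](C(C)C)(C(C)C)C(C)C.c1cc[nH+]cc1 | intermediate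
17 | pyridinium 3-[(2S,3R)-2-(4-hydroxy-3-methoxyphenyl)-3-(hydroxymethyl)-7-methoxy-2,3-dihydro-1-benzofuran-5-yl]propyl sulfate | COc1cc([C@H]2Oc3c(OC)cc(CCCOS(=O)(=O)[O-])cc3[C@@H]2CO)ccc1O.c1cc[nH+]cc1 | intermediate
18 | 3-[(2S,3R)-2-(4-hydroxy-3-methoxyphenyl)-3-(hydroxymethyl)-7-methoxy-2,3-dihydro-1-benzofuran-5-yl]propyl hydrogen sulfate | COc1cc([C@H]2Oc3c(OC)cc(CCCOS(=O)(=O)O)cc3[C@@H]2CO)ccc1O | target

**Step count and risks**

Total steps: 11. Longest linear sequence: 10 steps (steps 1 and 3 to 11).

Step 6 (Proposed new method). What may go wrong: direct ipso etherification of the aryl palladium alkoxide before the norbornene relay has delivered the methoxy group (ring closure without the C7 oxygen); sulfonyl transfer from the N-methoxy reagent to the alkoxide; β-hydride elimination from the palladium alkoxide with reduction of the C–I bond; or loss of the phenolic silyl group under carbonate at 100 °C. The fallback uses known chemistry: the methoxy group is brought in from the start and a single Ullmann etherification closes the ring. It sets out from compound 2, which is acylated as in step 1 with purchasable 2-(2-bromo-3-methoxyphenyl)acetic acid F1 to give the N-acyl oxazolidinone F2. The aldol reaction of step 3 with 6 should give the syn aldol adduct F3, LiBH4 the syn diol F4, and TIPSCl the primary silyl ether F5. CuI (copper iodide), 3,4,7,8-tetramethyl-1,10-phenanthroline and Cs2CO3 in toluene at 110 °C (intramolecular Ullmann C–O coupling of the aryl bromide with the secondary alcohol, both centres retained) should then close the ring, and the fallback comes back to the route at compound 12.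

Step 8. What may go wrong: protodeboronation of the electron-rich aryl boronate outrunning aryl transfer to rhodium, or Heck-type β-hydride elimination after acrylate insertion. The fallback installs the three carbons as an allyl group and oxidises its terminus. It sets out from compound 13: Suzuki–Miyaura allylation with allyl bromide (Pd(PPh3)4, K3PO4, THF/H2O, 60 °C) should give the 5-allyl dihydrobenzofuran F6; hydroboration with 9-BBN in THF and oxidation with NaBO3 should give the primary alcohol, and the fallback comes back to the route at compound 15.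

Step 11. What may go wrong: loss of the sulfate monoester by solvolysis, or acid-induced opening of the benzylic C2–O1 bond once the phenol is free (through a para-quinone methide, with loss of the trans configuration), while a charged sulfate is carried through fluoride treatment and purification. The fallback keeps the sulfate masked as a neutral diester until the last operation. It sets out from compound 15: 2,2,2-trichloroethyl chlorosulfate, Et3N and DMAP in THF should give the trichloroethyl sulfate diester F7; HF·pyridine should remove both silyl groups to give the neutral diol diester F8, which can be chromatographed. Zn dust and HCO2NH4 in MeOH (reductive removal of the trichloroethyl group) should give the ammonium sulfate salt F9, and brief cold cation exchange brings the fallback back to the route at compound 18.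

**Further compounds**

F1 | step 6 | 2-(2-bromo-3-methoxyphenyl)acetic acid | OC(=O)Cc1cccc(OC)c1Br
F2 | step 6 | (S)-4-benzyl-3-[2-(2-bromo-3-methoxyphenyl)acetyl]oxazolidin-2-one | O=C(Cc1cccc(OC)c1Br)N1[C@@H](Cc2ccccc2)COC1=O
F3 | step 6 | (S)-4-benzyl-3-[(2S,3S)-2-(2-bromo-3-methoxyphenyl)-3-hydroxy-3-[3-methoxy-4-(triisopropylsilyloxy)phenyl]propanoyl]oxazolidin-2-one | COc1cc([C@@H](O)[C@H](c2cccc(OC)c2Br)C(=O)N2[C@@H](Cc3ccccc3)COC2=O)ccc1O[Si](C(C)C)(C(C)C)C(C)C
F4 | step 6 | (1S,2R)-2-(2-bromo-3-methoxyphenyl)-1-[3-methoxy-4-(triisopropylsilyloxy)phenyl]propane-1,3-diol | COc1cc([C@@H](O)[C@H](c2cccc(OC)c2Br)CO)ccc1O[Si](C(C)C)(C(C)C)C(C)C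
F5 | step 6 | (1S,2R)-2-(2-bromo-3-methoxyphenyl)-1-[3-methoxy-4-(triisopropylsilyloxy)phenyl]-3-(triisopropylsilyloxy)propan-1-ol | COc1cc([C@@H](O)[C@H](c2cccc(OC)c2Br)CO[Si](C(C)C)(C(C)C)C(C)C)ccc1O[Si](C(C)C)(C(C)C)C(C)C
F6 | step 8 | (2S,3R)-5-allyl-7-methoxy-2-[3-methoxy-4-(triisopropylsilyloxy)phenyl]-3-[(triisopropylsilyloxy)methyl]-2,3-dihydro-1-benzofuran | COc1cc([C@H]2Oc3c(OC)cc(CC=C)cc3[C@@H]2CO[Si](C(C)C)(C(C)C)C(C)C)ccc1O[Si](C(C)C)(C(C)C)C(C)C
F7 | step 11 | 3-[(2S,3R)-7-methoxy-2-[3-methoxy-4-(triisopropylsilyloxy)phenyl]-3-[(triisopropylsilyloxy)methyl]-2,3-dihydro-1-benzofuran-5-yl]propyl 2,2,2-trichloroethyl sulfate | COc1cc([C@H]2Oc3c(OC)cc(CCCOS(=O)(=O)OCC(Cl)(Cl)Cl)cc3[C@@H]2CO[Si](C(C)C)(C(C)C)C(C)C)ccc1O[Si](C(C)C)(C(C)C)C(C)C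
F8 | step 11 | 3-[(2S,3R)-2-(4-hydroxy-3-methoxyphenyl)-3-(hydroxymethyl)-7-methoxy-2,3-dihydro-1-benzofuran-5-yl]propyl 2,2,2-trichloroethyl sulfate | COc1cc([C@H]2Oc3c(OC)cc(CCCOS(=O)(=O)OCC(Cl)(Cl)Cl)cc3[C@@H]2CO)ccc1O
F9 | step 11 | ammonium 3-[(2S,3R)-2-(4-hydroxy-3-methoxyphenyl)-3-(hydroxymethyl)-7-methoxy-2,3-dihydro-1-benzofuran-5-yl]propyl sulfate | COc1cc([C@H]2Oc3c(OC)cc(CCCOS(=O)(=O)[O-])cc3[C@@H]2CO)ccc1O.[NH4+]
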